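Ask where Qi stands highest when one charge goes through a closed flask, a dosed flask, or a tank with a short or a long stay.

the same everywhere: Ry 100 mM
- Sunday's: Gu 2 M; Xa 2 M; Ja 360 mM; run made earlier
- Friday's: Gu 2 M; Xa 2 M; Ja 240 mM; run made earlier
- Thursday's: Gu 2 M; Xa 2 M; Ja 540 mM; run made earlier
- Tuesday's: Gu 1 M; Xa 2 M; Ja 360 mM; run made earlier
- midnight: Gu 2.0 M; Xa 2.00 M; Ja 360 mM; one stirred flow tank at steady state, fed with the mixture as stated, mean residence time 150 min
- winter: Gu 2.0 M (fed, over 15.0 min); Xa 2.00 M; Ja 360 mM; all but Gu at the start; Gu goes in evenly over 15.0 min, the run ends at 15 min; time 15 min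
- dusk: Gu 2.0 M; Xa 2.00 M; Ja 360 mM; one stirred flow tank at steady state, fed with the mixture as stated, mean residence time 15 min
- dawn: Gu 2.0 M; Xa 2.00 M; Ja 360 mM; everything together in a closed stirred flask, run for 15 min; time 15 min

- Sunday's (time / min: Qi / %, Aj / %): 2.50: 13.8, 1.1; 5.00: 20.5, 3.9; 6.00: 22.7, 5.8; 10.0: 25.5, 11.8
- Friday's (time / min: Qi / %, Aj / %): 4.00: 20.7, 3.5; 8.00: 24.9, 10.4; 12.0: 25.9, 18.4; 15.0: 25.7, 24.3
- Thursday's (time / min: Qi / %, Aj / %): 1.33: 7.2, 0.2; 3.00: 13.0, 1.4; 6.00: 20.8, 4.1; 15.0: 26.1, 16.8
- Tuesday's (time / min: Qi / %, Aj / %): 1.33: 9.6, 0; 3.00: 16.2, 1.8; 6.00: 23.4, 6.1; 15.0: 25.6, 24.4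

(standard deviation of a reading: 0.3 percentage points)

- the stated concentrations are those of everything mixed, before any reaction; amounts are the same in each set-up
- what was read earlier has a scatter of 0.3 percentage points, one standard deviation
- on the list of suspects stand: Gu + Ry <-> Ry + Qi; Ry + Qi <-> Zo; Xa + Zo -> Ry + Aj; Ry + Ja <-> Wu
- the feed brings no volume worth counting
- the earlier runs were made in a closed, stirred flask

- the set-up with the highest amount of Qi at the outlet or at the end, in percent of the Gu put in ("none" if the first two lie within 2 percentage points) (midnight / winter / dusk / dawn / none)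
- amount of Qi at the outlet or at the end, in percent of the Gu put in, midnight
- amount of Qi at the outlet or at the end, in percent of the Gu put in, winter
- amount of Qi at the outlet or at the end, in percent of the Gu put in, dusk
- amount of Qi at the outlet or at the end, in percent of the Gu put in, dawn

Set two times against each other: the stay in the vessel and the lifetime of Qi against turning into Aj. Read the second from Sunday's run, which has the midnight tank's Ja and Ry. Between 6.00 min and 10.0 min Aj gains 6 percentage points while Qi averages 24.1%, which gives 16.1 min. Call this the drain lifetime, Qi divided by the rate at which Aj appears, a reading from Sunday's run that is here assumed to hold in the midnight tank as well.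

A steady tank makes Aj at that rate through one stay, so in the midnight tank Aj out is Qi out times the stay over the lifetime, 9.34. That stay is longer than the lifetime, so outflow takes less from Qi than the drain does, and Qi should stand to Gu as at the flat top of a closed run, where gain equals loss. Friday's run, though its Ja is 240 mM and not 360 mM, shows such a top in its readings, with Qi at 25.9% at 12.0 min and 25.7% at 15.0 min, and counting the rest at 12.0 min as Gu gives a ratio of Qi to Gu of 0.465. Taking Gu, Qi and Aj as summing to the feed, with Zo set aside although it can hold up to 5.00% of the Gu, midnight's Qi comes to 8.01%. Dawn, Sunday's charge closed, should lie near Friday's 25.7% and Thursday's 26.1% at 15.0 min, more than the figure for midnight.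

The forecast picks dawn and writes “Batch wins clearly”, with 26% in dawn, 20.5% in dusk, 20% in winter and 14.5% in midnight, where the reckoning here gives 8.01% instead.

The flask gives dawn: 25.8% in dawn, 20.4% in winter, 18.8% in dusk, 7.85% in midnight.

Gu + Ry ⇌ Ry + Qi (K = 1.00, k = 0.0260 /M/s); Ry + Qi ⇌ Zo (K = 48.0 /M, k = 0.0310 /M/s); Xa + Zo → Ry + Aj (k = 0.0120 /M/s); Ry + Ja ⇌ Wu, settled at all times (K = 3.00 /M) Midnight's tank holds 0.528 M of Xa, so Aj leaves at 73.6% of the Gu fed, 9.38 times the Qi beside it, against 9.34 lifetimes per stay. Dawn runs 0.934 lifetimes and ends with 20.5% of Aj, so on that lifetime its Qi averaged about 21.9%, less than its closing 25.8%.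

The data are calculated from invented constants; noise was put on by code.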